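**Plan**

- Retrosynthesis cuts the ester at two bonds at once, G1–C(=O) and C(=O)–O10, giving dienyl triflate 19, carbon monoxide 7 and triol 34. This is possible because the ester carbonyl sits on G1, the terminus of the G1=G2–G3=G4 diene of the seven-membered ring (G1–G5, G6, G10; G4 carries isopropyl; cyclopentane G6–G10 with methyl on G7), which is where a dienol triflate of the G1 ketone has its leaving group. The lactone half (C1 lactone carbonyl, O2, C3, C4=CH2, ring fusion C5/C9, C6, C7, C8, C10 = CH2OH) has a single primary hydroxyl (C10) beside a secondary (C7) and a tertiary (C8) one.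
- Triflate 19 is cut at the enol triflate, at G3=G4 (ring-closing metathesis), at G1–G2 (allyl Grignard on a Weinreb amide) and at G5–G4 (Negishi coupling), back to an all-cis cyclopentane lactone derived from (R)-pulegone.
- Triol 34 is cut at the C8–O and C10–O bonds (directed dihydroxylation), at C8–C9 (radical 5-exo-dig closure), at C7–C8 (acetylide addition) and at the lactone C3–O bond, back to an aldehyde acid made by excising C2 of (R)-carvone.
- Forward, acid half: cyclopentane by Favorskii contraction, then a butenolide ring that is hydrogenated and reopened, then the seven-membered ring by metathesis. Lactone half: the δ-lactone first, then the cyclopentane by radical cyclisation. The halves are joined last.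
- Stereochemistry: G7 comes from (R)-pulegone; G6 and G10 from hydrogenation anti to the G7 methyl. C5 comes from (R)-carvone; C7 from asymmetric transfer hydrogenation; C9 from the cis ring fusion enforced in the radical closure; C8 from osmylation directed syn to the C7 hydroxyl.

Key step: step 23

Remark: the sense of induction in step 18 is assigned by analogy with simple alkynyl methyl ketones; the (R,R)-catalyst would be used if the opposite sense were found.

**Route**

Step 1
Reactants: 1 (R)-pulegone
Product: 3 methyl (2R)-2-methyl-5-(propan-2-ylidene)cyclopentane-1-carboxylate (C-1 epimer mixture), via pulegone dibromide 2 (not isolated)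
Conditions: Br2, Et2O, −10 °C; then NaOMe, MeOH, reflux
Reagents that add atoms: sodium methoxide, [Na+].[O-]C
Why: Bromine adds to the exocyclic alkene and methoxide then triggers a Favorskii ring contraction with loss of the second bromide, which restores the isopropylidene group and leaves the remote methyl stereocentre untouched.

Step 2
Reactants: 3 methyl pulegenate
Product: 4 methyl (2R)-2-methyl-5-oxocyclopentane-1-carboxylate (keto/enol and C-1 epimer mixture)
Conditions: O3, CH2Cl2/MeOH, −78 °C; Me2S, −78 °C to rt
Reagents that add atoms: ozone, [O-][O+]=O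
Why: Ozonolysis cleaves the tetrasubstituted alkene to the ring ketone and acetone, the Me2S quench serving only to destroy the peroxidic acetone-derived fragment.

Step 3
Reactants: 4 keto ester
Product: 5 methyl (5R)-5-methyl-2-[(trifluoromethanesulfonyl)oxy]cyclopent-1-ene-1-carboxylate
Conditions: Tf2O, iPr2NEt, CH2Cl2, −78 °C
Reagents that add atoms: triflic anhydride, O=S(=O)(OS(=O)(=O)C(F)(F)F)C(F)(F)F
Why: O-sulfonylation of the β-keto ester enol gives the conjugated enol triflate (enol triflate formation), which also removes the epimerisable ester-bearing centre.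

Step 4
Reactants: 5 enol triflate
Product: 6 (3R)-2-(hydroxymethyl)-3-methylcyclopent-1-en-1-yl trifluoromethanesulfonate
Conditions: iBu2AlH (2.5 equiv), CH2Cl2, −78 °C; aqueous Rochelle salt work-up
Reagents that add atoms: none
Why: 1,2-Reduction of the enoate with iBu2AlH at −78 °C gives the allylic alcohol while the vinyl triflate is inert to hydride at this temperature.

Step 5
Reactants: 6 hydroxymethyl vinyl triflate; 7 carbon monoxide
Product: 8 (4R)-4-methyl-3,4,5,6-tetrahydro-1H-cyclopenta[c]furan-1-one
Conditions: Pd(PPh3)4 (5 mol %), CO (1 atm), Bu3N, MeCN, 65 °C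
Reagents that add atoms: none
Why: Zerovalent palladium inserts into the C–OTf bond, CO inserts and the neighbouring hydroxyl captures the acyl complex to close the butenolide (palladium-catalysed carbonylative lactonisation of a hydroxy vinyl triflate).

Step 6
Reactants: 8 butenolide
Product: 9 (3aR,4R,6aS)-4-methylhexahydro-1H-cyclopenta[c]furan-1-one (all-cis)
Conditions: H2 (30 bar), Rh/Al2O3, EtOAc, rt
Reagents that add atoms: none
Why: Catalytic syn hydrogenation of the tetrasubstituted alkene from the face opposite the C-4 methyl sets G6 and G10 together, giving the necessarily cis-fused lactone with both new hydrogens cis to the hydrogen on G7.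

Step 7
Reactants: 9 cis-fused lactone
Product: 11 methyl (1S,2R,3R)-2-(iodomethyl)-3-methylcyclopentane-1-carboxylate, via silyl ester 10 (not isolated)
Conditions: Me3SiI, CH2Cl2, rt; then MeOH, rt
Reagents that add atoms: iodotrimethylsilane, C[Si](C)(C)I; methanol, CO
Why: Iodide opens the O-silylated lactone by SN2 attack at the primary CH2–O carbon and the silyl ester is then esterified by methanol under the HI formed (iodotrimethylsilane lactone cleavage), with no stereocentre involved.

Step 8
Reactants: 11 iodo ester; 12 2-bromo-3-methylbut-1-ene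
Product: 14 methyl (1S,2R,3R)-3-methyl-2-(3-methyl-2-methylidenebutyl)cyclopentane-1-carboxylate, via alkylzinc iodide 13 (not isolated)
Conditions: Zn dust, LiCl, THF, 40 °C; then 12, Pd2(dba)3 (2.5 mol %), SPhos (10 mol %), THF, 50 °C
Reagents that add atoms: none
Why: Zinc inserts into the primary C–I bond without touching the ester, and Negishi cross-coupling with the alkenyl bromide forms the G5–G4 bond.

Step 9
Reactants: 14 ester
Product: 15 (1S,2R,3R)-N-methoxy-N,3-dimethyl-2-(3-methyl-2-methylidenebutyl)cyclopentane-1-carboxamide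
Conditions: MeNHOMe·HCl, iPrMgCl, THF, −20 to 0 °C
Reagents that add atoms: N,O-dimethylhydroxylamine hydrochloride, CNOC.Cl
Why: The chloromagnesium amide formed in the flask converts the ester directly into the Weinreb amide (ester aminolysis) at a temperature low enough that the cis α-centre G10 should not epimerise.

Step 10
Reactants: 15 Weinreb amide
Product: 16 1-[(1S,2R,3R)-3-methyl-2-(3-methyl-2-methylidenebutyl)cyclopentyl]but-3-en-1-one
Conditions: allylMgBr (1.5 equiv), THF, −78 to −20 °C; cold aqueous NH4Cl
Reagents that add atoms: allylmagnesium bromide, C=CC[Mg]Br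
Why: The chelated tetrahedral adduct blocks over-addition and releases the β,γ-unsaturated ketone only on cold buffered quench (Weinreb ketone synthesis), which forms the G1–G2 bond.

Step 11
Reactants: 16 diene ketone
Product: 17 (1R,3aS,8aR)-1-methyl-7-(propan-2-yl)-2,3,3a,5,8,8a-hexahydroazulen-4(1H)-one
Conditions: RuCl2(=CHPh)(H2IMes)(PCy3) (second-generation Grubbs catalyst, 5 mol %), 1,4-benzoquinone (10 mol %), CH2Cl2 (5 mM), 40 °C
Reagents that add atoms: none
Why: Ring-closing metathesis between the allyl and the 1,1-disubstituted alkene closes the seven-membered ring as its trisubstituted G3=G4 alkene, with benzoquinone suppressing hydride-mediated migration of the β,γ-alkene.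

Step 12
Reactants: 17 hydroazulenone
Product: 19 (1R,3aS,8aR)-1-methyl-7-(propan-2-yl)-1,2,3,3a,8,8a-hexahydroazulen-4-yl trifluoromethanesulfonate, via potassium dienolate 18 (not isolated)
Conditions: KN(SiMe3)2, THF, −78 °C; then PhNTf2, −78 to 0 °C
Reagents that add atoms: N-phenylbis(trifluoromethanesulfonimide), O=S(=O)(N(c1ccccc1)S(=O)(=O)C(F)(F)F)C(F)(F)F
Why: The hindered base removes the doubly activated G2 proton (α to the ketone and allylic) in preference to the tertiary G10 proton, and O-triflation of the extended enolate fixes the G1=G2–G3=G4 diene (kinetic enol triflate formation).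

Step 13
Reactants: 20 (R)-carvone
Product: 21 (1R,4R,6R)-1-methyl-4-(prop-1-en-2-yl)-7-oxabicyclo[4.1.0]heptan-2-one
Conditions: H2O2 (30 % aq.), NaOH (aq.), MeOH, 0 °C
Reagents that add atoms: hydrogen peroxide, OO
Why: Weitz–Scheffer nucleophilic epoxidation attacks only the enone alkene, anti to the side chain, and leaves the isopropenyl group untouched.

Step 14
Reactants: 21 carvone oxide
Product: 22 (1R,4R,6R)-4-(3-chloroprop-1-en-2-yl)-1-methyl-7-oxabicyclo[4.1.0]heptan-2-one
Conditions: Ca(OCl)2, solid CO2, CH2Cl2/H2O, 0 °C
Reagents that add atoms: calcium hypochlorite, [Ca+2].[O-]Cl.[O-]Cl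
Why: Hypochlorous acid generated in the flask undergoes an ene-type allylic chlorination of the 1,1-disubstituted alkene to give the 2-substituted allyl chloride, the epoxy ketone being inert.

Step 15
Reactants: 22 chloro epoxy ketone
Product: 24 (4R)-5-methylidene-4-(2-oxoethyl)oxan-2-one, via seco acid 23 (not isolated)
Conditions: H5IO6 (2.5 equiv), THF/H2O, rt; then NaHCO3 to pH 8, 40 °C
Reagents that add atoms: water, O
Why: Periodic acid hydrates the oxirane and cleaves first the glycol and then the resulting 1,2-diketone (Malaprade cleavage), excising C2 with its methyl as acetic acid, after which the carboxylate displaces the allylic chloride in a 6-exo-tet lactonisation that leaves the stereocentre (C5) untouched.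

Step 16
Reactants: 24 lactone aldehyde
Product: 25 (4R)-4-[2-hydroxy-4-(trimethylsilyl)but-3-yn-1-yl]-5-methylideneoxan-2-one (both carbinol epimers)
Conditions: Me3SiC≡CH, n-BuLi, THF, −78 °C; AcOH quench at −78 °C
Reagents that add atoms: ethynyltrimethylsilane, C#C[Si](C)(C)C
Why: The lithium acetylide adds to the aldehyde much faster than to the lactone at −78 °C (1,2-addition), and the carbinol centre needs no control because it is oxidised in the next step.

Step 17
Reactants: 25 propargylic alcohols
Product: 26 (4R)-5-methylidene-4-[2-oxo-4-(trimethylsilyl)but-3-yn-1-yl]oxan-2-one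
Conditions: Dess–Martin periodinane, NaHCO3, CH2Cl2, 0 °C to rt
Reagents that add atoms: none
Why: Dess–Martin oxidation converts the propargylic alcohol into the ynone under buffered, non-basic conditions that spare the lactone and both alkenes.

Step 18
Reactants: 26 ynone
Product: 27 (4R)-4-[(2S)-2-hydroxy-4-(trimethylsilyl)but-3-yn-1-yl]-5-methylideneoxan-2-one
Conditions: Ru[(S,S)-TsNCH(Ph)CH(Ph)NH](p-cymene) (2 mol %), iPrOH, rt
Reagents that add atoms: none
Why: Noyori asymmetric transfer hydrogenation of the alkynyl ketone under base-free conditions sets C7 by catalyst control, the (S,S)-catalyst being expected to give the (S)-carbinol with the alkynyl group as the large π-substituent.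

Step 19
Reactants: 27 silyl alkynol
Product: 28 (4R)-4-[(2S)-2-hydroxybut-3-yn-1-yl]-5-methylideneoxan-2-one
Conditions: Bu4NF, AcOH, THF, 0 °C
Reagents that add atoms: none
Why: Buffered fluoride cleaves the alkynyl C–Si bond (protodesilylation) without generating an alkoxide that could open the lactone.

Step 20
Reactants: 28 alkynol lactone
Product: 30 (3RS,4S)-5-methylidene-3-(phenylselanyl)-4-[(2S)-2-(trimethylsilyloxy)but-3-yn-1-yl]oxan-2-one, via bis-silylated ketene acetal 29 (not isolated)
Conditions: Me3SiOTf (2.5 equiv), Et3N (3 equiv), CH2Cl2, 0 °C; then PhSeBr (1.0 equiv), −78 °C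
Reagents that add atoms: trimethylsilyl triflate, C[Si](C)(C)OS(=O)(=O)C(F)(F)F; phenylselenyl bromide, Br[Se]c1ccccc1
Why: Soft enolisation silylates the hydroxyl and turns the lactone into its silyl ketene acetal, which is selenenylated at the α-carbon far faster than the alkyne or the methylidene group (α-selenenylation of a silyl ketene acetal).

Step 21
Reactants: 30 α-seleno lactone
Product: 32 (4aR,6S,7aR)-6-hydroxy-4,7-dimethylidenehexahydrocyclopenta[c]pyran-1(3H)-one, via cyclised silyl ether 31 (not isolated)
Conditions: Bu3SnH (slow addition), AIBN (cat.), benzene, 80 °C; then 1 M HCl, THF, 0 °C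
Reagents that add atoms: none
Why: The tin radical abstracts the phenylselanyl group and the α-lactone radical closes 5-exo-dig onto the alkyne carried by the adjacent ring carbon, so C9 is necessarily formed with a cis ring fusion, and the vinyl radical is reduced to the exocyclic methylene (reductive radical cyclisation) without any base that could move this alkene into conjugation.

Step 22
Reactants: 32 allylic alcohol
Product: 34 (4aR,6S,7S,7aR)-6,7-dihydroxy-7-(hydroxymethyl)-4-methylidenehexahydrocyclopenta[c]pyran-1(3H)-one, via osmate ester 33 (not isolated)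
Conditions: OsO4 (1.05 equiv), TMEDA (1.1 equiv), CH2Cl2, −78 °C; then aqueous NaHSO3, THF, 40 °C
Reagents that add atoms: osmium tetroxide, O=[Os](=O)(=O)=O
Why: The OsO4·TMEDA complex is hydrogen-bonded to the C7 hydroxyl and adds to the neighbouring exocyclic alkene syn to it (Donohoe directed dihydroxylation), which places the tertiary C8 hydroxyl cis to the C7 hydroxyl and the CH2OH on the convex face, while the C4 methylidene has no directing group.

Step 23
Reactants: 19 dienyl triflate; 7 carbon monoxide; 34 triol
Product: 35 nardostachysin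
Conditions: Pd(OAc)2 (10 mol %), dppp (12 mol %), CO (1 atm), iPr2NEt (2 equiv), DMF, 60 °C; 34 (1.3 equiv)
Reagents that add atoms: none
Why: Zerovalent palladium formed from Pd(OAc)2 and dppp inserts into the C–OTf bond of 19, CO inserts to give a dienoyl palladium complex, and the primary hydroxyl of 34 attacks it with base assistance to release the ester and regenerate the catalyst. The closest known reaction type is the palladium-catalysed alkoxycarbonylation of enol and dienyl triflates with alcohols. No ring is closed and no stereocentre is formed, so G6, G7 and G10 of 19 and C5, C7, C8 and C9 of 34 pass through unchanged. The step needs site selectivity among three hydroxyls and retention of the diene position: the C10 hydroxyl is the only primary one and lies on the convex face, whereas the C7 and C8 hydroxyls are secondary and tertiary and sit on the concave face beside the lactone, and the diene cannot move because the carbonyl enters exactly where the triflate leaves without a free dienoic acid ever being made. The allylic lactone C–O bond of 34 is a second possible site for zerovalent palladium, but insertion into the dienyl triflate is faster and an ionised allyl carboxylate can only reclose to the same lactone.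

**Compound list**

1 | (R)-pulegone, (5R)-5-methyl-2-(propan-2-ylidene)cyclohexan-1-one | C[C@@H]1CCC(=C(C)C)C(=O)C1 | starting material
2 | (5R)-2-bromo-2-(2-bromopropan-2-yl)-5-methylcyclohexan-1-one (pulegone dibromide, C-2 epimers) | C[C@@H]1CCC(Br)(C(C)(C)Br)C(=O)C1 | intermediate
3 | methyl (2R)-2-methyl-5-(propan-2-ylidene)cyclopentane-1-carboxylate (C-1 epimers) | C[C@@H]1CCC(=C(C)C)C1C(=O)OC | intermediate
4 | methyl (2R)-2-methyl-5-oxocyclopentane-1-carboxylate | C[C@@H]1CCC(=O)C1C(=O)OC | intermediate
5 | methyl (5R)-5-methyl-2-[(trifluoromethanesulfonyl)oxy]cyclopent-1-ene-1-carboxylate | C[C@@H]1CCC(OS(=O)(=O)C(F)(F)F)=C1C(=O)OC | intermediate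
6 | (3R)-2-(hydroxymethyl)-3-methylcyclopent-1-en-1-yl trifluoromethanesulfonate | C[C@@H]1CCC(OS(=O)(=O)C(F)(F)F)=C1CO | intermediate
7 | carbon monoxide | [C-]#[O+] | starting material
8 | (4R)-4-methyl-3,4,5,6-tetrahydro-1H-cyclopenta[c]furan-1-one | C[C@@H]1CCC2=C1COC2=O | intermediate
9 | (3aR,4R,6aS)-4-methylhexahydro-1H-cyclopenta[c]furan-1-one (all-cis) | O=C1OC[C@@H]2[C@H](C)CC[C@H]12 | intermediate
10 | trimethylsilyl (1S,2R,3R)-2-(iodomethyl)-3-methylcyclopentane-1-carboxylate | IC[C@@H]1[C@H](C)CC[C@@H]1C(=O)O[Si](C)(C)C | intermediate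
11 | methyl (1S,2R,3R)-2-(iodomethyl)-3-methylcyclopentane-1-carboxylate | IC[C@@H]1[C@H](C)CC[C@@H]1C(=O)OC | intermediate
12 | 2-bromo-3-methylbut-1-ene | C=C(Br)C(C)C | starting material
13 | {[(1R,2S,5R)-2-(methoxycarbonyl)-5-methylcyclopentyl]methyl}zinc iodide | I[Zn]C[C@@H]1[C@H](C)CC[C@@H]1C(=O)OC | intermediate
14 | methyl (1S,2R,3R)-3-methyl-2-(3-methyl-2-methylidenebutyl)cyclopentane-1-carboxylate | C=C(C(C)C)C[C@@H]1[C@H](C)CC[C@@H]1C(=O)OC | intermediate
15 | (1S,2R,3R)-N-methoxy-N,3-dimethyl-2-(3-methyl-2-methylidenebutyl)cyclopentane-1-carboxamide | C=C(C(C)C)C[C@@H]1[C@H](C)CC[C@@H]1C(=O)N(C)OC | intermediate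
16 | 1-[(1S,2R,3R)-3-methyl-2-(3-methyl-2-methylidenebutyl)cyclopentyl]but-3-en-1-one | C=C(C(C)C)C[C@@H]1[C@H](C)CC[C@@H]1C(=O)CC=C | intermediate
17 | (1R,3aS,8aR)-1-methyl-7-(propan-2-yl)-2,3,3a,5,8,8a-hexahydroazulen-4(1H)-one | O=C1CC=C(C(C)C)C[C@@H]2[C@H](C)CC[C@H]12 | intermediate
18 | potassium (1R,3aS,8aR)-1-methyl-7-(propan-2-yl)-1,2,3,3a,8,8a-hexahydroazulen-4-olate | [K+].[O-]C1=CC=C(C(C)C)C[C@@H]2[C@H](C)CC[C@H]12 | intermediate
19 | (1R,3aS,8aR)-1-methyl-7-(propan-2-yl)-1,2,3,3a,8,8a-hexahydroazulen-4-yl trifluoromethanesulfonate | O=S(=O)(OC1=CC=C(C(C)C)C[C@@H]2[C@H](C)CC[C@H]12)C(F)(F)F | intermediate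
20 | (R)-carvone, (5R)-2-methyl-5-(prop-1-en-2-yl)cyclohex-2-en-1-one | CC1=CC[C@H](CC1=O)C(C)=C | starting material
21 | (1R,4R,6R)-1-methyl-4-(prop-1-en-2-yl)-7-oxabicyclo[4.1.0]heptan-2-one | C[C@@]12O[C@@H]1C[C@H](CC2=O)C(C)=C | intermediate
22 | (1R,4R,6R)-4-(3-chloroprop-1-en-2-yl)-1-methyl-7-oxabicyclo[4.1.0]heptan-2-one | C[C@@]12O[C@@H]1C[C@H](CC2=O)C(=C)CCl | intermediate
23 | (3R)-3-(3-chloroprop-1-en-2-yl)-5-oxopentanoic acid | OC(=O)C[C@H](C(=C)CCl)CC=O | intermediate
24 | (4R)-5-methylidene-4-(2-oxoethyl)oxan-2-one | C=C1COC(=O)C[C@H]1CC=O | intermediate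
25 | (4R)-4-[2-hydroxy-4-(trimethylsilyl)but-3-yn-1-yl]-5-methylideneoxan-2-one (carbinol epimers) | C=C1COC(=O)C[C@H]1CC(O)C#C[Si](C)(C)C | intermediate
26 | (4R)-5-methylidene-4-[2-oxo-4-(trimethylsilyl)but-3-yn-1-yl]oxan-2-one | C=C1COC(=O)C[C@H]1CC(=O)C#C[Si](C)(C)C | intermediate
27 | (4R)-4-[(2S)-2-hydroxy-4-(trimethylsilyl)but-3-yn-1-yl]-5-methylideneoxan-2-one | C=C1COC(=O)C[C@H]1C[C@H](O)C#C[Si](C)(C)C | intermediate
28 | (4R)-4-[(2S)-2-hydroxybut-3-yn-1-yl]-5-methylideneoxan-2-one | C=C1COC(=O)C[C@H]1C[C@H](O)C#C | intermediate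
29 | trimethyl({(4R)-5-methylidene-4-[(2S)-2-(trimethylsilyloxy)but-3-yn-1-yl]-5,6-dihydro-4H-pyran-2-yl}oxy)silane | C=C1COC(O[Si](C)(C)C)=C[C@H]1C[C@H](O[Si](C)(C)C)C#C | intermediate
30 | (3RS,4S)-5-methylidene-3-(phenylselanyl)-4-[(2S)-2-(trimethylsilyloxy)but-3-yn-1-yl]oxan-2-one | C=C1COC(=O)C([Se]c2ccccc2)[C@H]1C[C@H](O[Si](C)(C)C)C#C | intermediate
31 | (4aR,6S,7aR)-4,7-dimethylidene-6-(trimethylsilyloxy)hexahydrocyclopenta[c]pyran-1(3H)-one | C=C1COC(=O)[C@@H]2[C@H]1C[C@H](O[Si](C)(C)C)C2=C | intermediate
32 | (4aR,6S,7aR)-6-hydroxy-4,7-dimethylidenehexahydrocyclopenta[c]pyran-1(3H)-one | C=C1COC(=O)[C@@H]2[C@H]1C[C@H](O)C2=C | intermediate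
33 | cyclic osmate ester of 34 across O8 and O10, TMEDA adduct | C=C1COC(=O)[C@@H]2[C@H]1C[C@H](O)[C@@]23CO[Os](=O)(=O)O3.CN(C)CCN(C)C | intermediate
34 | (4aR,6S,7S,7aR)-6,7-dihydroxy-7-(hydroxymethyl)-4-methylidenehexahydrocyclopenta[c]pyran-1(3H)-one | C=C1COC(=O)[C@@H]2[C@H]1C[C@H](O)[C@@]2(O)CO | intermediate
35 | nardostachysin, [(4aR,6S,7S,7aR)-6,7-dihydroxy-4-methylidene-1-oxooctahydrocyclopenta[c]pyran-7-yl]methyl (1R,3aS,8aR)-1-methyl-7-(propan-2-yl)-1,2,3,3a,8,8a-hexahydroazulene-4-carboxylate | C=C1COC(=O)[C@@H]2[C@H]1C[C@H](O)[C@@]2(O)COC(=O)C1=CC=C(C(C)C)C[C@@H]2[C@H](C)CC[C@H]12 | target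

**Step count and risks**

Total step count: 23. Longest linear sequence: 13 steps (steps 1–12, then step 23); the lactone half takes 10 steps (13–22) before the coupling.

Steps most likely to fail:

Step 23. The acyl palladium intermediate may be captured too slowly by a dilute, hindered polyol, so that its reduction or decomposition competes, and zerovalent palladium may ionise the allylic lactone of the triol. The fallback keeps the same two bonds but forms them in two operations, so that the triol never meets palladium. It sets out from 19, which is carbonylated in the presence of pentafluorophenol (Pd(OAc)2, dppp, CO, Et3N, DMF) to give the pentafluorophenyl dienoate F1. The acyl group is then transferred to the primary hydroxyl of 34 with DMAP and iPr2NEt in CH2Cl2 at 0 °C, which comes back to the route at 35.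

Step 22. Osmylation from the open convex face may override hydrogen-bond delivery and give the wrong C8 epimer, and the C4 methylidene may be osmylated in competition. The fallback replaces the bulky osmium complex by a covalently bound vanadium peroxide. It sets out from 32, which is epoxidised with VO(acac)2 and t-BuOOH in CH2Cl2 to give the syn epoxy alcohol F2. The oxirane is opened at its CH2 terminus with 4-nitrobenzoic acid and Ti(OiPr)4 to give the C10 4-nitrobenzoate F3, and the nitrobenzoate is removed with NaN3 in MeOH. This returns to the route at 34.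

Step 15. Hydration of the electron-poor oxirane by periodic acid may be incomplete, or the cleavage may stall at the diketone, and the aldehyde may be lost by aldol condensation during the basic lactonisation. The fallback separates hydration from cleavage. It sets out from 22, which is hydrated with aqueous HClO4 in THF to the keto diol F4. F4 is cleaved with NaIO4 in buffered aqueous THF to the seco acid 23, which is closed with NaHCO3 and catalytic NaI in DMF at rt. This returns to the route at 24.

Further compounds
F1 | step 23 | pentafluorophenyl (1R,3aS,8aR)-1-methyl-7-(propan-2-yl)-1,2,3,3a,8,8a-hexahydroazulene-4-carboxylate | O=C(Oc1c(F)c(F)c(F)c(F)c1F)C1=CC=C(C(C)C)C[C@@H]2[C@H](C)CC[C@H]12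
F2 | step 22 | (4aR,6S,7S,7aR)-6-hydroxy-4-methylidenehexahydrospiro[cyclopenta[c]pyran-7,2'-oxiran]-1(3H)-one (oxirane oxygen syn to the hydroxyl) | C=C1COC(=O)[C@@H]2[C@H]1C[C@H](O)[C@@]23CO3
F3 | step 22 | [(4aR,6S,7S,7aR)-6,7-dihydroxy-4-methylidene-1-oxooctahydrocyclopenta[c]pyran-7-yl]methyl 4-nitrobenzoate | C=C1COC(=O)[C@@H]2[C@H]1C[C@H](O)[C@@]2(O)COC(=O)c1ccc(cc1)[N+](=O)[O-]
F4 | step 15 | (5R)-5-(3-chloroprop-1-en-2-yl)-2,3-dihydroxy-2-methylcyclohexan-1-one | CC1(O)C(O)C[C@H](CC1=O)C(=C)CCl
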